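**Plan**
Retrosynthetic cuts, in order: the C1–C10 oxirane oxygen and the silyl ether; C3–C4 (ten-membered ring); the C8–O acyl bond (side-chain acid 28, itself cut at its two allylic C–O bonds); C7–C11 together with C11=C13 (γ-lactone); the C7–C8 oxirane oxygen; C6–C7.
Forward order: enyne 6 (C1–C3, C7–C10, C14) and iodoenal 10 (C4–C6, C15) are joined at C6–C7. Then follow the C7–C8 oxirane ring, the γ-lactone ring by C7–C11, the C8 ester, the ten-membered carbocycle by C3–C4, and the C1–C10 oxirane ring last.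
Enabling feature: C7 lies between two oxygen-bearing carbons (C6–O of the lactone ring, C8–O of the ester), and C11 and O8 stand anti across C7–C8. This is the imprint of a trans C7–C8 oxirane opened at C7 by a C11 carbanion that hangs on O6 (C11–C12–O–C6–C7 is the lactone ring).
Helper: a diethoxyphosphoryl group on C11 carries the negative charge during ring closure. It then leaves in a Horner–Wadsworth–Emmons reaction with formaldehyde, which delivers C13.
Stereochemistry: C6, C7 and C8 come from one Sharpless kinetic resolution, with C7 inverted in the ring closure. C3 comes from peripheral hydride attack on the macrocyclic enone and C1/C10 from peripheral epoxidation. The 4Z geometry comes from hydroalumination–iodination, 1(10)E from the Wittig reaction, and both side-chain E-alkenes from SN2' Mitsunobu reactions.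

Key step: step 10

Remark: locants C1–C15 follow the germacrane numbering of the target (C12 lactone carbonyl, C13 exocyclic methylene, C14 on C10, C15 on C4); compounds 1, 7, 18, 19, 24 and all reagents are taken to be commercial; R/S letters change where iodine or the oxirane alters the priorities, the geometry does not.

**Part A: enyne 6 (C1–C3, C7–C10, C14)**

Step 1
Reactants: 1 3-[(4-methoxybenzyl)oxy]propan-1-ol
Product: 3 ethyl (E)-5-[(4-methoxybenzyl)oxy]-2-methylpent-2-enoate, via aldehyde 2 (not isolated)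
Conditions: IBX, Ph3P=C(Me)CO2Et, DMSO, rt
Reagents that add atoms: ethyl 2-(triphenylphosphoranylidene)propanoate, CCOC(=O)C(C)=P(c1ccccc1)(c1ccccc1)c1ccccc1
Why: One-pot IBX oxidation and Wittig olefination; the stabilised α-branched ylide traps the aldehyde as it forms and should give the E-enoate (future C1=C10 with C9 trans to C2).

Step 2
Reactants: 3 ethyl (E)-5-[(4-methoxybenzyl)oxy]-2-methylpent-2-enoate
Product: 4 (E)-5-[(4-methoxybenzyl)oxy]-2-methylpent-2-en-1-ol
Conditions: i-Bu2AlH (2.2 equiv), CH2Cl2, −78 °C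
Reagents that add atoms: none
Why: 1,2-Reduction of the enoate with i-Bu2AlH at low temperature gives the allylic alcohol without touching the alkene geometry or the PMB ether.

Step 3
Reactants: 4 (E)-5-[(4-methoxybenzyl)oxy]-2-methylpent-2-en-1-ol
Product: 5 (E)-5-bromo-4-methylpent-3-en-1-yl 4-methoxybenzyl ether
Conditions: CBr4, PPh3, CH2Cl2, 0 °C
Reagents that add atoms: carbon tetrabromide, BrC(Br)(Br)Br
Why: Appel bromination runs under neutral conditions by SN2 at the primary allylic carbon, so the E geometry is kept.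

Step 4
Reactants: 5 (E)-5-bromo-4-methylpent-3-en-1-yl 4-methoxybenzyl ether
Product: 6 (E)-4-methylhept-3-en-6-yn-1-yl 4-methoxybenzyl ether
Conditions: HC≡CMgBr, CuI (10 mol %), THF, 0 °C to rt
Reagents that add atoms: ethynylmagnesium bromide, C#C[Mg]Br
Why: Copper-catalysed alkynylation of an allylic bromide with an alkynyl Grignard reagent; attack at the primary carbon is favoured because the other allyl terminus is fully substituted, which gives the skipped enyne.

**Part B: iodoenal 10 (C4–C6, C15)**

Step 5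
Reactants: 7 but-2-yn-1-ol
Product: 9 (Z)-3-iodobut-2-en-1-ol, via cyclic alkenylalanate 8 (not isolated)
Conditions: NaAlH2(OCH2CH2OMe)2, THF, 0 °C to rt; then I2, −78 °C
Reagents that add atoms: iodine, [I][I]
Why: Hydroxyl-directed trans-hydroalumination of the propargylic alcohol places aluminium on C4 inside a five-membered alanate ring, and iodinolysis with retention gives the Z-iodide (iodine cis to the carbinol carbon), which fixes the 4Z geometry of the target.

Step 6
Reactants: 9 (Z)-3-iodobut-2-en-1-ol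
Product: 10 (Z)-3-iodobut-2-enal
Conditions: MnO2, CH2Cl2, rt, dark
Reagents that add atoms: none
Why: Allylic oxidation with MnO2 is neutral and should leave the Z-iodoalkene unchanged if the aldehyde is used at once.

**Part C: union, oxirane, lactone**

Step 7
Reactants: 6 (E)-4-methylhept-3-en-6-yn-1-yl 4-methoxybenzyl ether; 10 (Z)-3-iodobut-2-enal
Product: 13 rac-(2Z,5E,8E)-2-iodo-11-[(4-methoxybenzyl)oxy]-8-methylundeca-2,5,8-trien-4-ol, via alkenylzirconocene chloride 11 (not isolated), via alkenyl(methyl)zinc 12 (not isolated)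
Conditions: Cp2Zr(H)Cl, CH2Cl2, rt; Me2Zn, toluene, −65 °C; then 10, 0 °C
Reagents that add atoms: none
Why: Hydrozirconation adds Zr–H syn and terminally to the alkyne (E-alkenyl metal at C7), transmetalation to zinc allows 1,2-addition to enal 10 (C6–C7 bond), and the vinyl iodide is inert in the absence of palladium or nickel; C6 is formed racemic.

Step 8
Reactants: 13 rac-(2Z,5E,8E)-2-iodo-11-[(4-methoxybenzyl)oxy]-8-methylundeca-2,5,8-trien-4-ol
Product: 14 (1R,2Z)-3-iodo-1-[(2R,3R)-3-{(2E)-5-[(4-methoxybenzyl)oxy]-2-methylpent-2-en-1-yl}oxiran-2-yl]but-2-en-1-ol (6R,7R,8R)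
Conditions: Ti(Oi-Pr)4 (15 mol %), D-(−)-diisopropyl tartrate (18 mol %), t-BuOOH (0.5 equiv), 4 Å molecular sieves, CH2Cl2, −20 °C
Reagents that add atoms: tert-butyl hydroperoxide, CC(C)(C)OO
Why: Sharpless kinetic resolution: with D-(−)-tartrate the (6S)-enantiomer of 13 is epoxidised much faster than (6R)-13 (which stays behind and is separated), only at the E-disubstituted allylic C7=C8 bond and from the face that gives the erythro (6R,7R,8R)-epoxy alcohol, while the iodine-bearing Z-alkene is deactivated and C1=C10 is not allylic to the hydroxyl.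

Step 9
Reactants: 14 epoxy alcohol (6R,7R,8R)
Product: 15 (diethoxyphosphoryl)acetate of 14 (6R,7S,8R, geometry unchanged)
Conditions: (EtO)2P(O)CH2CO2H, DCC, DMAP (cat.), CH2Cl2, 0 °C to rt
Reagents that add atoms: (diethoxyphosphoryl)acetic acid, CCOP(=O)(CC(=O)O)OCC
Why: Steglich esterification of the secondary alcohol under neutral conditions leaves the oxirane and C6 untouched and installs C11, C12 and the phosphoryl helper.

Step 10
Reactants: 15 (diethoxyphosphoryl)acetate of 14
Product: 17 (4R,5S)-4-{(1R,3E)-1-hydroxy-6-[(4-methoxybenzyl)oxy]-3-methylhex-3-en-1-yl}-5-[(1Z)-2-iodoprop-1-en-1-yl]-3-methylideneoxolan-2-one (6S,7R,8R), via cesium phosphonate carbanion 16 (not isolated)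
Conditions: Cs2CO3 (1.1 equiv), DMF, rt to 50 °C; then 37 % aq. CH2O, 0 °C to rt
Reagents that add atoms: formaldehyde, C=O
Why: Proposed new method: Cs2CO3 deprotonates C11, the carbanion attacks C7 opposite to the C7–O bond of the oxirane and releases the C8 alkoxide, which is at once protonated by the still acidic C11–H, so that the phosphonate-stabilised lactone carbanion 16 with a free 8-OH waits in the flask until aqueous formaldehyde turns it by Horner–Wadsworth–Emmons olefination into the C11=C13 methylene group and expels the helper as diethyl phosphate. The closest known reaction types are the intermolecular opening of epoxides by phosphonoacetate anions to α-phosphono-γ-lactones, the cyclisation of epoxy nitrile and epoxy malonate carbanions, the 5-exo opening of 2,3-epoxy alcohols at C2 by tethered carbamate or imidate nitrogen, and the methylenation of α-phosphono lactones with formaldehyde; new is the ester tether between carbanion and oxirane. The γ-lactone ring (C11, C12, O, C6, C7) closes in the 5-exo-tet mode, and because the charge is held by the exocyclic phosphoryl group the C11 lone pair can turn out of the ester plane towards C7, which a plain ester enolate (endocyclic enolate, poor overlap, O-alkylation to a ketene acetal) cannot do. C7 is set by inversion at the oxirane carbon, C8 keeps the oxirane configuration and C6 is untouched, so the erythro epoxy alcohol gives the 6,7-trans lactone with the 8-hydroxyl placed as in the target. The step needs C7 over C8 (five-membered exo against six-membered endo closure, collinear attack possible only at C7), C- over O-alkylation (soft, doubly stabilised carbanion with cesium in DMF), and no phosphoryl shift, cyclopropane formation or translactonisation (no alkoxide survives the internal proton transfer); the vinyl iodide, the PMB ether and the remote alkene do not react with this weak base.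

**Part D: side-chain acid 28**

Step 11
Reactants: 18 tert-butyl acrylate; 19 [(tert-butyldimethylsilyl)oxy]acetaldehyde
Product: 20 tert-butyl 4-[(tert-butyldimethylsilyl)oxy]-3-hydroxy-2-methylidenebutanoate (racemic)
Conditions: DABCO, MeOH, rt
Reagents that add atoms: none
Why: Morita–Baylis–Hillman reaction; the α-silyloxy aldehyde is a reactive acceptor and the racemic carbinol centre disappears in step 12.

Step 12
Reactants: 20 tert-butyl 4-[(tert-butyldimethylsilyl)oxy]-3-hydroxy-2-methylidenebutanoate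
Product: 21 tert-butyl (E)-2-(acetoxymethyl)-4-[(tert-butyldimethylsilyl)oxy]but-2-enoate
Conditions: AcOH, PPh3, DIAD, THF, 0 °C
Reagents that add atoms: acetic acid, CC(=O)O
Why: Mitsunobu reaction of a Morita–Baylis–Hillman alcohol in its SN2' mode: acetate attacks the methylene terminus of the activated allylic alcohol and allylic 1,3-strain places the CH2OTBS group trans to the ester, which gives the E-alkene.

Step 13
Reactants: 21 tert-butyl (E)-2-(acetoxymethyl)-4-[(tert-butyldimethylsilyl)oxy]but-2-enoate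
Product: 23 (E)-2-(acetoxymethyl)-4-[(tert-butyldimethylsilyl)oxy]but-2-enoic acid, via trimethylsilyl ester 22 (not isolated)
Conditions: TMSOTf, 2,6-lutidine, CH2Cl2, 0 °C; aqueous work-up
Reagents that add atoms: none
Why: Silyl triflate-mediated cleavage of the tert-butyl ester (loss of isobutene) buffered by 2,6-lutidine spares the TBS ether and the allylic acetate, and the silyl ester is hydrolysed on work-up.

Step 14
Reactants: 18 tert-butyl acrylate; 24 acetaldehyde
Product: 25 tert-butyl 3-hydroxy-2-methylidenebutanoate (racemic)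
Conditions: DABCO, neat, sealed flask, rt
Reagents that add atoms: none
Why: Morita–Baylis–Hillman reaction of a simple aliphatic aldehyde; the racemic centre disappears in step 15.

Step 15
Reactants: 25 tert-butyl 3-hydroxy-2-methylidenebutanoate; 23 (E)-2-(acetoxymethyl)-4-[(tert-butyldimethylsilyl)oxy]but-2-enoic acid
Product: 26 tert-butyl (E)-2-({[(E)-2-(acetoxymethyl)-4-[(tert-butyldimethylsilyl)oxy]but-2-enoyl]oxy}methyl)but-2-enoate
Conditions: PPh3, DIAD, THF, 0 °C
Reagents that add atoms: none
Why: SN2' Mitsunobu reaction as in step 12 with acid 23 as the pronucleophile joins the two C5 acids and sets the second E-alkene (methyl trans to the ester carbonyl).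

Step 16
Reactants: 26 tert-butyl diester
Product: 28 (E)-2-({[(E)-2-(acetoxymethyl)-4-[(tert-butyldimethylsilyl)oxy]but-2-enoyl]oxy}methyl)but-2-enoic acid, via trimethylsilyl ester 27 (not isolated)
Conditions: TMSOTf, 2,6-lutidine, CH2Cl2, 0 °C; aqueous work-up
Reagents that add atoms: none
Why: Same silyl triflate-mediated tert-butyl ester cleavage as in step 13; the two allylic esters, the acetate and the TBS ether are not ionised under the buffered conditions.

**Part E: ester, ten-membered ring, oxirane**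

Step 17
Reactants: 17 lactone alcohol (6S,7R,8R); 28 side-chain acid
Product: 30 8-O-acyl derivative of 17 (acyl = residue of 28; 6S,7R,8R), via mixed anhydride 29 (not isolated)
Conditions: 28, 2,4,6-Cl3C6H2COCl, Et3N, toluene, rt; then 17, DMAP, 0 °C to rt
Reagents that add atoms: none
Why: Yamaguchi esterification activates the α-branched enoic acid enough to acylate the only hydroxyl (C8–OH, retention at C8) before base can move the lactone or the alkenes.

Step 18
Reactants: 30 8-O-acyl lactone PMB ether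
Product: 31 primary alcohol (C3–OH free; 6S,7R,8R)
Conditions: DDQ, CH2Cl2/pH 7 buffer, 0 °C
Reagents that add atoms: none
Why: Oxidative PMB cleavage with DDQ acts on the electron-rich benzyl ether only and leaves the TBS ether, the vinyl iodide, the esters and the alkenes untouched.

Step 19
Reactants: 31 primary alcohol
Product: 32 β,γ-unsaturated aldehyde (C3 = CHO; 6S,7R,8R)
Conditions: Dess–Martin periodinane, NaHCO3, CH2Cl2, 0 °C
Reagents that add atoms: none
Why: Buffered Dess–Martin oxidation gives the β,γ-unsaturated aldehyde without moving C1=C10 into conjugation; it is used at once.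

Step 20
Reactants: 32 β,γ-unsaturated aldehyde
Product: 34 (6R,7R,8R)-8-acyloxy-3-hydroxygermacra-1(10)E,4Z,11(13)-trien-12,6-olide (acyl = residue of 28; both C3 epimers), via alkenylchromium dichloride 33 (not isolated)
Conditions: CrCl2 (10 equiv), NiCl2 (1 mol % of the CrCl2), DMSO/THF, rt, slow addition, 1 mM
Reagents that add atoms: none
Why: Nozaki–Hiyama–Kishi reaction: zerovalent nickel inserts into the C4–I bond, the alkenyl group passes to trivalent chromium with retention of the Z geometry and adds to the C3 aldehyde under neutral conditions that esters, enoates, the silyl ether and the α-methylene lactone tolerate, high dilution favouring closure of the ten-membered ring; the C3 configuration formed here (expected mainly 3R, chromium alkoxide on the outside) is erased in step 21.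

Step 21
Reactants: 34 macrocyclic allylic alcohol (C3 epimers)
Product: 35 (6R,7R,8R)-8-acyloxy-3-oxogermacra-1(10)E,4Z,11(13)-trien-12,6-olide
Conditions: Dess–Martin periodinane, NaHCO3, CH2Cl2, 0 °C
Reagents that add atoms: none
Why: Dess–Martin oxidation of the only free hydroxyl merges both C3 epimers into one enone under buffered conditions that should not move C1=C10 into conjugation.

Step 22
Reactants: 35 macrocyclic enone
Product: 36 (3S,6R,7R,8R)-8-acyloxy-3-hydroxygermacra-1(10)E,4Z,11(13)-trien-12,6-olide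
Conditions: NaBH4, CeCl3·7H2O, MeOH/THF, −78 °C
Reagents that add atoms: none
Why: Luche reduction: in the ten-membered ring the C3 carbonyl is twisted out of the C4=C5 plane and its inner face is covered by C1/C10, so hydride can come only from the periphery and pushes the oxygen under the ring towards C10 (3S, 3β), and 1,2-addition at −78 °C should outrun conjugate reduction of the α-methylene lactone.

Step 23
Reactants: 36 (3S)-allylic alcohol
Product: 37 (1R,3S,6R,7R,8R,10R)-1,10-epoxide (TBS ether of the target)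
Conditions: m-CPBA (1.0 equiv), NaHCO3, CH2Cl2, −20 to 0 °C
Reagents that add atoms: 3-chloroperoxybenzoic acid, O=C(OO)c1cccc(Cl)c1
Why: Prilezhaev epoxidation: the strained trialkyl-substituted E-C1=C10 bond is the only electron-rich alkene (C4=C5 carries two allylic C–O bonds, all others are conjugated to carbonyls), and in the preferred conformer (C14 on the β face, alkene plane perpendicular to the ring) only its outer face is open, which gives the trans (1R,10R)-oxirane.

Step 24
Reactants: 37 TBS ether of the target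
Product: 38 target CNP0193678.1
Conditions: Et3N·3HF, MeCN, 0 °C to rt
Reagents that add atoms: none
Why: Desilylation with the nearly neutral Et3N·3HF removes the primary allylic TBS ether without opening the oxirane, migrating the acetate or adding to the α-methylene lactone.

**Compound list**

1 | 3-[(4-methoxybenzyl)oxy]propan-1-ol | OCCCOCc1ccc(OC)cc1 | starting material
2 | 3-[(4-methoxybenzyl)oxy]propanal | O=CCCOCc1ccc(OC)cc1 | intermediate
3 | ethyl (E)-5-[(4-methoxybenzyl)oxy]-2-methylpent-2-enoate | CCOC(=O)/C(C)=C/CCOCc1ccc(OC)cc1 | intermediate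
4 | (E)-5-[(4-methoxybenzyl)oxy]-2-methylpent-2-en-1-ol | OC/C(C)=C/CCOCc1ccc(OC)cc1 | intermediate
5 | (E)-5-bromo-4-methylpent-3-en-1-yl 4-methoxybenzyl ether | BrC/C(C)=C/CCOCc1ccc(OC)cc1 | intermediate
6 | (E)-4-methylhept-3-en-6-yn-1-yl 4-methoxybenzyl ether | C#CC/C(C)=C/CCOCc1ccc(OC)cc1 | intermediate
7 | but-2-yn-1-ol | CC#CCO | starting material
8 | sodium 2,2-bis(2-methoxyethoxy)-3-methyl-2,5-dihydro-1,2-oxaluminol-2-uide (cyclic alkenylalanate) | CC1=CCO[Al-]1(OCCOC)OCCOC.[Na+] | intermediate
9 | (Z)-3-iodobut-2-en-1-ol | C/C([I])=C/CO | intermediate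
10 | (Z)-3-iodobut-2-enal | C/C([I])=C/C=O | intermediate
11 | chloro{(1E,4E)-7-[(4-methoxybenzyl)oxy]-4-methylhepta-1,4-dien-1-yl}zirconocene | Cl[Zr](/C=C/C/C(C)=C/CCOCc1ccc(OC)cc1)(C1C=CC=C1)C1C=CC=C1 | intermediate
12 | {(1E,4E)-7-[(4-methoxybenzyl)oxy]-4-methylhepta-1,4-dien-1-yl}(methyl)zinc | C[Zn]/C=C/C/C(C)=C/CCOCc1ccc(OC)cc1 | intermediate
13 | rac-(2Z,5E,8E)-2-iodo-11-[(4-methoxybenzyl)oxy]-8-methylundeca-2,5,8-trien-4-ol | C/C([I])=C/C(O)/C=C/C/C(C)=C/CCOCc1ccc(OC)cc1 | intermediate
14 | (1R,2Z)-3-iodo-1-[(2R,3R)-3-{(2E)-5-[(4-methoxybenzyl)oxy]-2-methylpent-2-en-1-yl}oxiran-2-yl]but-2-en-1-ol | C/C([I])=C/[C@@H](O)[C@H]1O[C@@H]1C/C(C)=C/CCOCc1ccc(OC)cc1 | intermediate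
15 | (1R,2Z)-3-iodo-1-[(2S,3R)-3-{(2E)-5-[(4-methoxybenzyl)oxy]-2-methylpent-2-en-1-yl}oxiran-2-yl]but-2-en-1-yl (diethoxyphosphoryl)acetate | C/C([I])=C/[C@@H](OC(=O)CP(=O)(OCC)OCC)[C@H]1O[C@@H]1C/C(C)=C/CCOCc1ccc(OC)cc1 | intermediate
16 | cesium salt of the C11 carbanion of the α-(diethoxyphosphoryl) lactone (C6–C8 as in 17) | [Cs+].CCOP(=O)(OCC)[C-]1C(=O)O[C@H](/C=C(/C)[I])[C@H]1[C@H](O)C/C(C)=C/CCOCc1ccc(OC)cc1 | intermediate
17 | (4R,5S)-4-{(1R,3E)-1-hydroxy-6-[(4-methoxybenzyl)oxy]-3-methylhex-3-en-1-yl}-5-[(1Z)-2-iodoprop-1-en-1-yl]-3-methylideneoxolan-2-one | C=C1C(=O)O[C@H](/C=C(/C)[I])[C@H]1[C@H](O)C/C(C)=C/CCOCc1ccc(OC)cc1 | intermediate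
18 | tert-butyl acrylate | C=CC(=O)OC(C)(C)C | starting material
19 | [(tert-butyldimethylsilyl)oxy]acetaldehyde | O=CCO[Si](C)(C)C(C)(C)C | starting material
20 | tert-butyl 4-[(tert-butyldimethylsilyl)oxy]-3-hydroxy-2-methylidenebutanoate (racemic) | C=C(C(O)CO[Si](C)(C)C(C)(C)C)C(=O)OC(C)(C)C | intermediate
21 | tert-butyl (E)-2-(acetoxymethyl)-4-[(tert-butyldimethylsilyl)oxy]but-2-enoate | CC(C)(C)OC(=O)/C(=C/CO[Si](C)(C)C(C)(C)C)COC(C)=O | intermediate
22 | trimethylsilyl (E)-2-(acetoxymethyl)-4-[(tert-butyldimethylsilyl)oxy]but-2-enoate | C[Si](C)(C)OC(=O)/C(=C/CO[Si](C)(C)C(C)(C)C)COC(C)=O | intermediate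
23 | (E)-2-(acetoxymethyl)-4-[(tert-butyldimethylsilyl)oxy]but-2-enoic acid | OC(=O)/C(=C/CO[Si](C)(C)C(C)(C)C)COC(C)=O | intermediate
24 | acetaldehyde | CC=O | starting material
25 | tert-butyl 3-hydroxy-2-methylidenebutanoate (racemic) | C=C(C(C)O)C(=O)OC(C)(C)C | intermediate
26 | tert-butyl (E)-2-({[(E)-2-(acetoxymethyl)-4-[(tert-butyldimethylsilyl)oxy]but-2-enoyl]oxy}methyl)but-2-enoate | CC(C)(C)OC(=O)/C(=C/C)COC(=O)/C(=C/CO[Si](C)(C)C(C)(C)C)COC(C)=O | intermediate
27 | trimethylsilyl ester of 28 | C[Si](C)(C)OC(=O)/C(=C/C)COC(=O)/C(=C/CO[Si](C)(C)C(C)(C)C)COC(C)=O | intermediate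
28 | (E)-2-({[(E)-2-(acetoxymethyl)-4-[(tert-butyldimethylsilyl)oxy]but-2-enoyl]oxy}methyl)but-2-enoic acid | OC(=O)/C(=C/C)COC(=O)/C(=C/CO[Si](C)(C)C(C)(C)C)COC(C)=O | intermediate
29 | mixed anhydride of 28 and 2,4,6-trichlorobenzoic acid | O=C(OC(=O)/C(=C/C)COC(=O)/C(=C/CO[Si](C)(C)C(C)(C)C)COC(C)=O)c1c(Cl)cc(Cl)cc1Cl | intermediate
30 | 8-O-acyl derivative of 17 (acyl = residue of 28; 6S,7R,8R) | C=C1C(=O)O[C@H](/C=C(/C)[I])[C@H]1[C@H](OC(=O)/C(=C/C)COC(=O)/C(=C/CO[Si](C)(C)C(C)(C)C)COC(C)=O)C/C(C)=C/CCOCc1ccc(OC)cc1 | intermediate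
31 | primary alcohol from 30 (C3–OH free) | C=C1C(=O)O[C@H](/C=C(/C)[I])[C@H]1[C@H](OC(=O)/C(=C/C)COC(=O)/C(=C/CO[Si](C)(C)C(C)(C)C)COC(C)=O)C/C(C)=C/CCO | intermediate
32 | β,γ-unsaturated aldehyde from 31 (C3 = CHO) | C=C1C(=O)O[C@H](/C=C(/C)[I])[C@H]1[C@H](OC(=O)/C(=C/C)COC(=O)/C(=C/CO[Si](C)(C)C(C)(C)C)COC(C)=O)C/C(C)=C/CC=O | intermediate
33 | (Z)-alkenylchromium dichloride from 32 (Cr on C4) | C=C1C(=O)O[C@H](/C=C(/C)[Cr](Cl)Cl)[C@H]1[C@H](OC(=O)/C(=C/C)COC(=O)/C(=C/CO[Si](C)(C)C(C)(C)C)COC(C)=O)C/C(C)=C/CC=O | intermediate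
34 | (6R,7R,8R)-8-acyloxy-3-hydroxygermacra-1(10)E,4Z,11(13)-trien-12,6-olide, both C3 epimers | C=C1C(=O)O[C@@H]2/C=C(/C)C(O)C/C=C(\C)C[C@@H](OC(=O)/C(=C/C)COC(=O)/C(=C/CO[Si](C)(C)C(C)(C)C)COC(C)=O)[C@@H]12 | intermediate
35 | (6R,7R,8R)-8-acyloxy-3-oxogermacra-1(10)E,4Z,11(13)-trien-12,6-olide | C=C1C(=O)O[C@@H]2/C=C(/C)C(=O)C/C=C(\C)C[C@@H](OC(=O)/C(=C/C)COC(=O)/C(=C/CO[Si](C)(C)C(C)(C)C)COC(C)=O)[C@@H]12 | intermediate
36 | (3S,6R,7R,8R)-8-acyloxy-3-hydroxygermacra-1(10)E,4Z,11(13)-trien-12,6-olide | C=C1C(=O)O[C@@H]2/C=C(/C)[C@@H](O)C/C=C(\C)C[C@@H](OC(=O)/C(=C/C)COC(=O)/C(=C/CO[Si](C)(C)C(C)(C)C)COC(C)=O)[C@@H]12 | intermediate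
37 | (1R,3S,6R,7R,8R,10R)-1,10-epoxide of 36 (TBS ether of the target) | C=C1C(=O)O[C@@H]2/C=C(/C)[C@@H](O)C[C@H]3O[C@]3(C)C[C@@H](OC(=O)/C(=C/C)COC(=O)/C(=C/CO[Si](C)(C)C(C)(C)C)COC(C)=O)[C@@H]12 | intermediate
38 | CNP0193678.1, (1R,3S,6R,7R,8R,10R)-1,10-epoxy-3-hydroxy-8-acyloxygermacra-4Z,11(13)-dien-12,6-olide | C=C1C(=O)O[C@@H]2/C=C(/C)[C@@H](O)C[C@H]3O[C@]3(C)C[C@@H](OC(=O)/C(=C/C)COC(=O)/C(=C/CO)COC(C)=O)[C@@H]12 | target

**Step count**
Total step count: 24.
Longest linear sequence: 16 (steps 1–4, 7–10, 17–24).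

**Steps most likely to fail**

Step 10. The ring closure may stall because the ester stays in its extended rotamer. The ester enolate oxygen may also attack C7 in place of C11. The fallback uses known radical chemistry at the ether oxidation level; it sets out from 14 and comes back at 30. O-Alkylation of 14 (NaH, propargyl bromide, Bu4NI, THF) gives the propargyl ether F1. Cp2TiCl (made from Cp2TiCl2 and Zn in THF, a trivalent titanium reagent) opens the oxirane homolytically, and the C7 radical closes 5-exo-dig onto the alkyne, again forming C7–C11. Hydrogen uptake then gives the 3-methylidenetetrahydrofuran alcohol F2, with C8 retained and the ring substituents trans. Yamaguchi esterification with 28 gives the ester F3. Allylic oxidation of the doubly activated C12 methylene (CrO3·3,5-dimethylpyrazole, CH2Cl2, −20 °C) returns to 30.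

Step 20. Oligomerisation may compete with ring closure, the β,γ-unsaturated aldehyde may slip into conjugation, and low-valent nickel may consume the allylic esters of the side chain. The fallback postpones the esterification and relies on chemoselective oxidations instead of protecting groups; it sets out from 17 and comes back at 35. DDQ removes the PMB group from 17 and gives the diol F4. TEMPO/PhI(OAc)2 oxidises only the primary hydroxyl and gives the hydroxy aldehyde F5. CrCl2/NiCl2 under high dilution closes the ring and gives the macrocyclic diol F6. MnO2 oxidises only the allylic C3 hydroxyl and gives the hydroxy enone F7. Yamaguchi esterification of its single hydroxyl (C8) with 28 returns to 35.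

Step 23. Facial selectivity may be poor if a second ring conformer is populated, and the C3 hydroxyl may direct the peracid to C4=C5. The fallback sets C1/C10 by reagent control before the ring exists; it sets out from 31 and comes back at 37. Shi epoxidation of 31 (D-fructose-derived ketone catalyst, KHSO5 as 2KHSO5·KHSO4·K2SO4, K2CO3, MeCN/dimethoxymethane/aqueous buffer, 0 °C) attacks the only electron-rich alkene and gives the epoxy alcohol F8 (1R,10R). Buffered Dess–Martin oxidation gives the epoxy aldehyde F9. The Nozaki–Hiyama–Kishi ring closure gives the macrocyclic epoxy alcohol F10. Dess–Martin oxidation gives the epoxy enone F11. Luche reduction from the periphery returns to 37.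

**Further compounds**
F1 | step 10 | propargyl ether of 14 | C/C([I])=C/[C@@H](OCC#C)[C@H]1O[C@@H]1C/C(C)=C/CCOCc1ccc(OC)cc1
F2 | step 10 | 3-methylidenetetrahydrofuran alcohol (C12 = CH2 analogue of 17) | C=C1CO[C@H](/C=C(/C)[I])[C@H]1[C@H](O)C/C(C)=C/CCOCc1ccc(OC)cc1
F3 | step 10 | 8-O-acyl derivative of F2 (acyl = residue of 28) | C=C1CO[C@H](/C=C(/C)[I])[C@H]1[C@H](OC(=O)/C(=C/C)COC(=O)/C(=C/CO[Si](C)(C)C(C)(C)C)COC(C)=O)C/C(C)=C/CCOCc1ccc(OC)cc1
F4 | step 20 | diol (17 without PMB) | C=C1C(=O)O[C@H](/C=C(/C)[I])[C@H]1[C@H](O)C/C(C)=C/CCO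
F5 | step 20 | hydroxy aldehyde (C3 = CHO, 8-OH free) | C=C1C(=O)O[C@H](/C=C(/C)[I])[C@H]1[C@H](O)C/C(C)=C/CC=O
F6 | step 20 | (6R,7R,8R)-3,8-dihydroxygermacra-1(10)E,4Z,11(13)-trien-12,6-olide, both C3 epimers | C=C1C(=O)O[C@@H]2/C=C(/C)C(O)C/C=C(\C)C[C@@H](O)[C@@H]12
F7 | step 20 | (6R,7R,8R)-8-hydroxy-3-oxogermacra-1(10)E,4Z,11(13)-trien-12,6-olide | C=C1C(=O)O[C@@H]2/C=C(/C)C(=O)C/C=C(\C)C[C@@H](O)[C@@H]12
F8 | step 23 | (1R,10R)-epoxy alcohol from 31 | C=C1C(=O)O[C@H](/C=C(/C)[I])[C@H]1[C@H](OC(=O)/C(=C/C)COC(=O)/C(=C/CO[Si](C)(C)C(C)(C)C)COC(C)=O)C[C@@]2(C)O[C@@H]2CCO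
F9 | step 23 | (1R,10R)-epoxy aldehyde | C=C1C(=O)O[C@H](/C=C(/C)[I])[C@H]1[C@H](OC(=O)/C(=C/C)COC(=O)/C(=C/CO[Si](C)(C)C(C)(C)C)COC(C)=O)C[C@@]2(C)O[C@@H]2CC=O
F10 | step 23 | macrocyclic 1,10-epoxy-3-hydroxy compound, both C3 epimers | C=C1C(=O)O[C@@H]2/C=C(/C)C(O)C[C@H]3O[C@]3(C)C[C@@H](OC(=O)/C(=C/C)COC(=O)/C(=C/CO[Si](C)(C)C(C)(C)C)COC(C)=O)[C@@H]12
F11 | step 23 | macrocyclic 1,10-epoxy-3-oxo compound | C=C1C(=O)O[C@@H]2/C=C(/C)C(=O)C[C@H]3O[C@]3(C)C[C@@H](OC(=O)/C(=C/C)COC(=O)/C(=C/CO[Si](C)(C)C(C)(C)C)COC(C)=O)[C@@H]12
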